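Count turnovers first: the product made per catalyst charged by a given time, a turnover number.

| flask | substrate | reagent | free catalyst | remark | time |
|---|---|---|---|---|---|
| north-west | 0.25 M | 0.30 M (fed, over 5.0 h) | 0.35 mM | run made earlier; the fed solution adds 0.10 times the starting volume |  |
| south-west | 0.25 M | 0.30 M (fed, over 5.0 h) | 0.78 mM | run made earlier; the fed solution adds 0.10 times the starting volume |  |
| north-east | 0.50 M | 0.30 M (fed, over 5.0 h) | 0.52 mM | run made earlier; the fed solution adds 0.10 times the starting volume |  |
| flask | 0.25 M | 0.300 M (fed, over 5.0 h) | 0.52 mM | the fed solution adds 0.10 times the starting volume | 10 h |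

| run | time / h | product / % | substrate / % |
|---|---|---|---|
| north-west | 0.833 | 3.5 | 97.6 |
| north-west | 1.33 | 6.7 | 92.7 |
| north-west | 2.00 | 12.9 | 86.7 |
| north-west | 4.00 | 34.7 | 66.2 |
| north-west | 6.00 | 53.4 | 43.4 |
| north-west | 10.0 | 78.0 | 22.3 |
| south-west | 0.833 | 6.9 | 94.7 |
| south-west | 1.33 | 13.1 | 86.6 |
| south-west | 2.00 | 25.1 | 76.9 |
| south-west | 4.00 | 57.3 | 43.3 |
| south-west | 6.00 | 85.6 | 13.6 |
| south-west | 10.0 | 100.1 | 2.1 |
| north-east | 0.833 | 1.7 | 97.1 |
| north-east | 1.50 | 5.8 | 94.9 |
| north-east | 3.00 | 18.6 | 82.2 |
| north-east | 5.00 | 31.2 | 68.8 |
| north-east | 10.0 | 49.3 | 51.5 |

(each reading ± 1 percentage point)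

- for product the idle complex is counted in
- charges are per starting volume, the dose included; the dosed solution carries all of it
- reactions considered so far: reagent + catalyst intermediate A -> catalyst intermediate B; free catalyst + product <-> idle complex; substrate + free catalyst -> catalyst intermediate A; catalyst intermediate C -> free catalyst + product; catalyst intermediate B -> catalyst intermediate C; catalyst intermediate A -> spent catalyst

- the product in the flask at 10 h, as a percentage of the substrate charged
- the substrate in the flask at 10 h, as a percentage of the substrate charged

The north-east run has the flask's charges of free catalyst and reagent, but twice the substrate, and at 10.0 h it still holds 51.5% of that substrate. It reads 474 turnovers by then. I call this the ten-hour reach: product formed per catalyst charged by that time, at this charge of free catalyst and reagent, with substrate still standing. The flask needs 481 turnovers to use up its substrate, about the reach. So the reach covers 98.6% of the flask's substrate charge, a reading that carries the scatter. I take this as my own estimate from above for the flask's product at 10 h, not as its yield, and it stands higher than the forecast.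

The forecast gives 89% product and 11% substrate, on the ground that “The flask needs only about 430 turnovers, so this should slow it rather than stop it”.

The flask gives 91.2% product and 8.63% substrate.

    reagent + catalyst intermediate A → catalyst intermediate B (k = 1600 /M/h)
    free catalyst + product ⇌ idle complex, settled at all times (K = 3.30 /M)
    substrate + free catalyst → catalyst intermediate A (k = 6300 /M/h)
    catalyst intermediate C → free catalyst + product (k = 630 /h)
    catalyst intermediate B → catalyst intermediate C (k = 61000 /h)
    catalyst intermediate A → spent catalyst (k = 0.180 /h)

At 10.0 h, 66.5% of the catalyst charged to the flask stands as spent catalyst. The flask has made 438 turnovers, fewer than the reach.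

In the neighbour charged with 0.62 M of substrate, the reach gives 39.8% product at 10 h. That flask gives 40.1%.

The numbers in the tables were computed on assumed constants, noise included.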